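**Assumption:** the target SMILES has no stereocentre and no stereogenic double bond, so the flavone is achiral and needs no stereocontrol; compounds 1, 2, 5 and 6 are taken as catalogue chemicals.

## Retrosynthetic overview

1. The C2–C1′ bond is cut with reversed polarity: chromone C2, normally the electrophilic enone β-carbon and a masked acyl carbon, becomes the nucleophile (a 2-zinciochromone, i.e. an α-metalated enol ether / β-acylvinyl anion at the homoenolate level). Ring B is the electrophile, an aryl iodide.
2. The chromone 4 comes from 2′,6′-dihydroxy-4′-methoxyacetophenone plus one carbon from DMF-DMA. The two phenols are equivalent, so either one closes ring C and the other remains as the 5-OH, with no protecting groups.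
3. The aryl iodide 7 comes from 1,2,3,4-tetramethoxybenzene by iodination; symmetry allows only one mono-iodide.
4. Ring order: rings A and B are bought intact; ring C (the pyranone) is the only ring formed, in step 1, before the coupling.

## Route

**Step 1**
Reactants: 1 1-(2,6-dihydroxy-4-methoxyphenyl)ethan-1-one; 2 N,N-dimethylformamide dimethyl acetal
Product: 4 5-hydroxy-7-methoxy-4H-chromen-4-one, via enaminone 3 (not isolated)
Conditions: DMF-DMA (1.3 equiv), toluene, 80 °C; then conc. HCl, CH2Cl2, 40 °C
Reagents that add atoms: N,N-dimethylformamide dimethyl acetal, COC(OC)N(C)C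
Why: Amide-acetal condensation at the acetyl CH3 gives the vinylogous amide, and acid then drives intramolecular O-addition with loss of dimethylamine (enaminone chromone synthesis); either of the two equivalent phenols can cyclise, leaving the other as the chelated 5-OH.

**Step 2**
Reactants: 5 1,2,3,4-tetramethoxybenzene; 6 N-iodosuccinimide
Product: 7 1-iodo-2,3,4,5-tetramethoxybenzene
Conditions: NIS (1.05 equiv), TFA (0.3 equiv), MeCN, 0 → 25 °C, dark
Reagents that add atoms: N-iodosuccinimide, O=C1CCC(=O)N1I
Why: Electrophilic aromatic iodination of a very electron-rich arene; C5 and C6 of 5 are equivalent by symmetry, so mono-iodination gives a single regioisomer.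

**Step 3**
Reactants: 4 5-hydroxy-7-methoxy-4H-chromen-4-one; 7 1-iodo-2,3,4,5-tetramethoxybenzene
Product: 9 5-hydroxy-7-methoxy-2-(2,3,4,5-tetramethoxyphenyl)-4H-chromen-4-one, via 2-zinciochromone 8 (not isolated)
Conditions: TMP2Zn·2MgCl2·2LiCl (1.2 equiv; TMP = 2,2,6,6-tetramethylpiperidide), THF, −30 → 25 °C; then 7 (1.1 equiv), Pd(OAc)2 (3 mol %), SPhos (6 mol %), 50 °C; 1 M HCl work-up
Reagents that add atoms: none
Why: Proposed new method: the first amide equivalent deprotonates the 5-OH to a divalent-metal phenoxide that chelates the C4 carbonyl (the role an external Lewis acid such as MgCl2 plays in the C2-zincation of 5,7-dialkoxychromones), the second removes the most acidic ring C–H at C2 to give a 2-zinciochromone in which the normally electrophilic C2 is the nucleophile, and zerovalent palladium formed from Pd(OAc)2/SPhos joins it to the electrophilic ipso carbon of 7 by Negishi coupling; the closest known reaction type is the Lewis-acid-triggered C2–H zincation/Negishi arylation of O-alkylated chromones (my recollection is that the MgCl2-containing base is the C2-selective one, which should be checked), extended here to the free 5-hydroxy compound, and no stereocentre is formed.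

## Compound list

1 | 1-(2,6-dihydroxy-4-methoxyphenyl)ethan-1-one (2′,6′-dihydroxy-4′-methoxyacetophenone) | CC(=O)c1c(O)cc(OC)cc1O | starting material
2 | N,N-dimethylformamide dimethyl acetal | COC(OC)N(C)C | starting material
3 | (E)-3-(dimethylamino)-1-(2,6-dihydroxy-4-methoxyphenyl)prop-2-en-1-one | CN(C)/C=C/C(=O)c1c(O)cc(OC)cc1O | intermediate
4 | 5-hydroxy-7-methoxy-4H-chromen-4-one | COc1cc(O)c2c(=O)ccoc2c1 | intermediate
5 | 1,2,3,4-tetramethoxybenzene | COc1ccc(OC)c(OC)c1OC | starting material
6 | N-iodosuccinimide | O=C1CCC(=O)N1I | starting material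
7 | 1-iodo-2,3,4,5-tetramethoxybenzene | COc1cc(I)c(OC)c(OC)c1OC | intermediate
8 | 2-zinciochromone: C2-zincated 7-methoxy-5-oxido-4H-chromen-4-one, drawn as the monomeric divalent-zinc species (an aggregate with MgCl2 and LiCl in solution) | COc1cc([O-])c2c(=O)cc([Zn+])oc2c1 | intermediate
9 | 5-hydroxy-7-methoxy-2-(2,3,4,5-tetramethoxyphenyl)-4H-chromen-4-one (5-hydroxy-7,2′,3′,4′,5′-pentamethoxyflavone, C20H20O8, achiral) | COc1cc(O)c2c(=O)cc(-c3cc(OC)c(OC)c(OC)c3OC)oc2c1 | target

## Step count and risk

Total steps: 3. Longest linear sequence: 2 steps (1 → 4 → 9, or 5 → 7 → 9).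

**Step 3 (most likely to fail).** The phenoxide may make the chromone too electron-rich for clean C2 zincation, or the chelate may be poorly soluble. The fallback sets out from 4 and returns at 9. The phenol is capped first: 4 is O-methylated (MeI, K2CO3, DMF, 50 °C) to 5,7-dimethoxy-4H-chromen-4-one F1, the substrate class on which C2-zincation is established. TMP2Zn·2MgCl2·2LiCl (0.6 equiv, THF, −30 °C) then gives bis(5,7-dimethoxy-4-oxo-4H-chromen-2-yl)zinc F2. Negishi coupling of this with 7 (Pd(OAc)2, SPhos, THF, 50 °C) gives 5,7-dimethoxy-2-(2,3,4,5-tetramethoxyphenyl)-4H-chromen-4-one F3. BCl3 (1.5 equiv, CH2Cl2, −78 → 0 °C) then cleaves only the methyl ether peri to the C4 carbonyl, by chelation control, to give 9. This costs two extra steps but keeps the same bond construction.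

**Step 1.** DMF-DMA can O-methylate an acidic phenol, and ring closure may be incomplete. The fallback sets out from 1 and returns at 4. It replaces the amide-acetal condensation by a Claisen formylation: 1 with NaH (4.5 equiv) and ethyl formate in THF gives, after acidification, 3-(2,6-dihydroxy-4-methoxyphenyl)-3-oxopropanal F4 (largely as its cyclic hemiacetal). This is dehydrated with HCl in AcOH at 60 °C to 4.

**Step 2.** Di-iodination or oxidative demethylation of the very electron-rich arene to a quinone is possible. The fallback sets out from 5 and returns at 7. It replaces electrophilic substitution by directed ortho-metalation: n-BuLi/TMEDA in THF at 0 °C gives (2,3,4,5-tetramethoxyphenyl)lithium F5, which is quenched with I2 at −78 °C to 7.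

## Further compounds

F1 | step 3 | 5,7-dimethoxy-4H-chromen-4-one | COc1cc(OC)c2c(=O)ccoc2c1
F2 | step 3 | bis(5,7-dimethoxy-4-oxo-4H-chromen-2-yl)zinc | COc1cc(OC)c2c(=O)cc([Zn]c3cc(=O)c4c(OC)cc(OC)cc4o3)oc2c1
F3 | step 3 | 5,7-dimethoxy-2-(2,3,4,5-tetramethoxyphenyl)-4H-chromen-4-one | COc1cc(OC)c2c(=O)cc(-c3cc(OC)c(OC)c(OC)c3OC)oc2c1
F4 | step 1 | 3-(2,6-dihydroxy-4-methoxyphenyl)-3-oxopropanal | O=CCC(=O)c1c(O)cc(OC)cc1O
F5 | step 2 | (2,3,4,5-tetramethoxyphenyl)lithium | [Li]c1cc(OC)c(OC)c(OC)c1OC
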